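**Retrosynthetic overview**
- The target 14 comes from its 3-O-methoxymethyl ether 13 by mild acid cleavage of the acetal, the only step after ring formation.
- Ring C of 13 is opened at O1–C8a. In ring A, C8a is ortho to C4a, which carries the C4 carbonyl, and only meta to the prenyloxy carbon C7. A fluorine at C8a is therefore activated for displacement, and O1 can be supplied by the ring B ketone oxygen of diketone 11, so no ring A phenol has to be differentiated.
- Diketone 11 is cut at the future C3–C4 bond into the lithium enolate 10 of the MOM-protected hydroxy ketone 9 and the acyl imidazolide 5.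
- 5 comes from 2-fluoro-4-hydroxybenzoic acid 1 and prenyl bromide 2; 9 comes from bromo ketone 6.
- Rings A and B are bought; ring C is the only ring formed (step 7).

Key step: step 7

Assumption: the C2 centre of diketone 11 is racemic and enolisable and becomes sp2 in step 7, so the achiral target needs no stereocontrol; the carboxylate of step 2 and the diketonate of step 6 are only protonated on work-up and are counted as their neutral products.

**Route**

Step 1
Reactants: 1 2-fluoro-4-hydroxybenzoic acid; 2 prenyl bromide
Product: 3 3-methylbut-2-en-1-yl 2-fluoro-4-[(3-methylbut-2-en-1-yl)oxy]benzoate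
Conditions: 2 (2.3 equiv), K2CO3 (3 equiv), DMF, rt → 40 °C
Reagents that add atoms: prenyl bromide (compound 2), CC(C)=CCBr
Why: Double Williamson-type SN2 O-alkylation of the carboxylate and the phenoxide by the primary allylic bromide in DMF should give the prenyl ester and prenyl ether together, the aryl fluoride being inert to carbonate at this temperature.

Step 2
Reactants: 3 3-methylbut-2-en-1-yl 2-fluoro-4-[(3-methylbut-2-en-1-yl)oxy]benzoate
Product: 4 2-fluoro-4-[(3-methylbut-2-en-1-yl)oxy]benzoic acid
Conditions: LiOH·H2O (3 equiv), THF/H2O 3:1, 40 °C; then 1 M HCl to pH 3, 0 °C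
Reagents that add atoms: lithium hydroxide, [Li+].[OH-]
Why: Saponification (acyl–oxygen ester hydrolysis) should cleave only the ester, since the aryl prenyl ether is base-stable and the fluorine sits on a ring deactivated as its carboxylate, and methanol is left out so that no alkoxide can displace fluoride.

Step 3
Reactants: 4 2-fluoro-4-[(3-methylbut-2-en-1-yl)oxy]benzoic acid
Product: 5 {2-fluoro-4-[(3-methylbut-2-en-1-yl)oxy]phenyl}(1H-imidazol-1-yl)methanone
Conditions: CDI (1.1 equiv), CH2Cl2, rt; cold H2O wash, dry, concentrate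
Reagents that add atoms: 1,1'-carbonyldiimidazole, O=C(n1ccnc1)n1ccnc1
Why: Carboxylic acid activation with CDI gives a neutral acyl imidazolide that is reactive enough to C-acylate a lithium enolate yet survives the brief cold wash that removes the N–H acidic imidazole before the enolate step.

Step 4
Reactants: 6 2-bromo-1-(3,4-dimethoxyphenyl)ethanone
Product: 8 1-(3,4-dimethoxyphenyl)-2-hydroxyethanone, via formate ester 7 (not isolated)
Conditions: HCO2Na (4 equiv), EtOH/H2O 4:1, reflux
Reagents that add atoms: sodium formate, [Na+].[O-]C=O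
Why: SN2 displacement of the phenacyl bromide by formate followed by solvolysis of the labile formate ester in the same flask is an established conversion of α-bromo ketones into α-hydroxy ketones and avoids the side reactions of direct hydroxide treatment.

Step 5
Reactants: 8 1-(3,4-dimethoxyphenyl)-2-hydroxyethanone
Product: 9 1-(3,4-dimethoxyphenyl)-2-(methoxymethoxy)ethanone
Conditions: MOMCl (1.5 equiv), i-Pr2NEt (2 equiv), CH2Cl2, 0 °C → rt
Reagents that add atoms: chloromethyl methyl ether, COCCl
Why: MOM protection (O-alkylation of the primary alcohol by the chloromethyl ether with an amine base) masks the hydroxyl as an acetal that is stable to the strong base of step 6 and the carbonate of step 7.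

Step 6
Reactants: 9 1-(3,4-dimethoxyphenyl)-2-(methoxymethoxy)ethanone; 5 {2-fluoro-4-[(3-methylbut-2-en-1-yl)oxy]phenyl}(1H-imidazol-1-yl)methanone
Product: 11 rac-1-{2-fluoro-4-[(3-methylbut-2-en-1-yl)oxy]phenyl}-3-(3,4-dimethoxyphenyl)-2-(methoxymethoxy)propane-1,3-dione, via lithium enolate 10 (not isolated)
Conditions: LiN(SiMe3)2 (2.2 equiv), THF, −78 °C; then 5 (1.0 equiv), −78 → 0 °C; AcOH quench
Reagents that add atoms: none
Why: Crossed Claisen-type C-acylation of a lithium enolate by an acyl imidazolide, in which the chelated (Z)-enolate of the α-alkoxy ketone should attack the acyl carbon at −78 °C much faster than it could displace the aryl fluoride, while the second equivalent of base holds the more acidic product as its lithium diketonate until the quench; the new C2 centre is formed racemic and is lost in step 7.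

Step 7
Reactants: 11 rac-1-{2-fluoro-4-[(3-methylbut-2-en-1-yl)oxy]phenyl}-3-(3,4-dimethoxyphenyl)-2-(methoxymethoxy)propane-1,3-dione
Product: 13 2-(3,4-dimethoxyphenyl)-3-(methoxymethoxy)-7-[(3-methylbut-2-en-1-yl)oxy]-4H-chromen-4-one, via potassium enolate 12 (not isolated)
Conditions: K2CO3 (2.5 equiv), anhydrous DMF, 80–100 °C
Reagents that add atoms: none
Why: K2CO3 removes the C2 proton of the diketone, and the oxygen on the ring B (veratroyl) carbonyl of the potassium enolate adds to the fluorine-bearing carbon C8a to give a Meisenheimer-type anion whose charge runs through C4a into the C4 carbonyl (and to C6 and C8, never onto the prenyloxy carbon C7), after which loss of fluoride restores ring A. The closest known reaction type is the base-mediated intramolecular SNAr cyclisation of 1-(2-fluoroaryl)-1,3-diketones to chromones and flavones. Ring C closes by a six-membered addition–elimination at an sp2 carbon, formally 6-exo-trig with respect to the arene C8a=C8 bond and equally describable as a 6-endo addition–elimination on the vinylogous acyl fluoride C4=O/C4a=C8a. No stereocentre is created, and the racemic C2 of 11 becomes the sp2 carbon C3. The selectivity needed is O-attack by the ring B carbonyl oxygen at C8a, which the substrate secures because C-attack would require a four-membered ring, the ring A carbonyl oxygen cannot reach its own ring, and the methoxymethyl ether prevents the C3 oxygen from closing a five-membered benzofuran-3-one. The medium is basic and non-nucleophilic, so the aryl prenyl ether and the MOM acetal should survive, and the temperature lies well below that of an aromatic Claisen rearrangement.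

Step 8
Reactants: 13 2-(3,4-dimethoxyphenyl)-3-(methoxymethoxy)-7-[(3-methylbut-2-en-1-yl)oxy]-4H-chromen-4-one
Product: 14 2-(3,4-dimethoxyphenyl)-3-hydroxy-7-[(3-methylbut-2-en-1-yl)oxy]-4H-chromen-4-one (target)
Conditions: HCl (0.5 M), MeOH/THF 2:1, rt → 40 °C, stopped at full conversion
Reagents that add atoms: none
Why: Acid-catalysed acetal cleavage (MOM deprotection) in which the acetal on the enolic, phenol-like O3 ionises readily to a methoxymethyl cation trapped by methanol, whereas ionisation of the vinylogous-ester prenyl ether at O7 needs stronger acid or heat, so dilute HCl near room temperature should free the 3-hydroxyl with the prenyl ether intact.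

**Compound list**

1 | 2-fluoro-4-hydroxybenzoic acid | O=C(O)c1ccc(O)cc1F | starting material
2 | prenyl bromide (1-bromo-3-methylbut-2-ene) | CC(C)=CCBr | starting material
3 | 3-methylbut-2-en-1-yl 2-fluoro-4-[(3-methylbut-2-en-1-yl)oxy]benzoate | CC(C)=CCOC(=O)c1ccc(OCC=C(C)C)cc1F | intermediate
4 | 2-fluoro-4-[(3-methylbut-2-en-1-yl)oxy]benzoic acid | O=C(O)c1ccc(OCC=C(C)C)cc1F | intermediate
5 | {2-fluoro-4-[(3-methylbut-2-en-1-yl)oxy]phenyl}(1H-imidazol-1-yl)methanone | O=C(c1ccc(OCC=C(C)C)cc1F)n1ccnc1 | intermediate
6 | 2-bromo-1-(3,4-dimethoxyphenyl)ethanone | COc1ccc(C(=O)CBr)cc1OC | starting material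
7 | 2-(3,4-dimethoxyphenyl)-2-oxoethyl formate | COc1ccc(C(=O)COC=O)cc1OC | intermediate
8 | 1-(3,4-dimethoxyphenyl)-2-hydroxyethanone | COc1ccc(C(=O)CO)cc1OC | intermediate
9 | 1-(3,4-dimethoxyphenyl)-2-(methoxymethoxy)ethanone | COCOCC(=O)c1ccc(OC)c(OC)c1 | intermediate
10 | lithium (Z)-1-(3,4-dimethoxyphenyl)-2-(methoxymethoxy)ethen-1-olate | [Li+].COCO/C=C(\[O-])c1ccc(OC)c(OC)c1 | intermediate
11 | rac-1-{2-fluoro-4-[(3-methylbut-2-en-1-yl)oxy]phenyl}-3-(3,4-dimethoxyphenyl)-2-(methoxymethoxy)propane-1,3-dione | COCOC(C(=O)c1ccc(OCC=C(C)C)cc1F)C(=O)c1ccc(OC)c(OC)c1 | intermediate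
12 | potassium enolate of 11, enolate oxygen on the ring B carbonyl carbon and cis to the ring A aroyl group (E) | [K+].[O-]/C(c1ccc(OC)c(OC)c1)=C(OCOC)\C(=O)c1ccc(OCC=C(C)C)cc1F | intermediate
13 | 2-(3,4-dimethoxyphenyl)-3-(methoxymethoxy)-7-[(3-methylbut-2-en-1-yl)oxy]-4H-chromen-4-one | COCOc1c(-c2ccc(OC)c(OC)c2)oc2cc(OCC=C(C)C)ccc2c1=O | intermediate
14 | 2-(3,4-dimethoxyphenyl)-3-hydroxy-7-[(3-methylbut-2-en-1-yl)oxy]-4H-chromen-4-one | COc1ccc(-c2oc3cc(OCC=C(C)C)ccc3c(=O)c2O)cc1OC | target

**Step count**

Total steps: 8. Longest linear sequence: 6 steps (steps 1, 2, 3, 6, 7, 8); the ring B branch (steps 4, 5) joins at step 6.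

**Steps most likely to fail, with fallbacks**

1. Step 7. Fluoride displacement may be slow, because the activating carbonyl is part of the enolate and ring A carries an alkoxy donor. Retro-Claisen cleavage of the diketone by adventitious hydroxide or by dimethylamine from hot DMF could then outrun ring closure. The fallback sets out from 2 and comes back at 14 by chalcone oxidation. Commercial 2',4'-dihydroxyacetophenone is prenylated at the non-chelated 4'-hydroxyl with 2 (K2CO3, acetone, reflux) to give 1-{2-hydroxy-4-[(3-methylbut-2-en-1-yl)oxy]phenyl}ethanone F1. Claisen–Schmidt condensation with commercial 3,4-dimethoxybenzaldehyde (KOH, EtOH, rt) should give (E)-3-(3,4-dimethoxyphenyl)-1-{2-hydroxy-4-[(3-methylbut-2-en-1-yl)oxy]phenyl}prop-2-en-1-one F2. Algar–Flynn–Oyamada oxidative cyclisation (30% H2O2, NaOH, MeOH, 0 °C → rt) should then give 14 directly; alkaline peroxide does not attack the electron-rich prenyl alkene.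

2. Step 6. The ambident enolate may be acylated on oxygen, or proton transfer between enolate and product may stall the reaction. The fallback sets out from 3 and 10 and comes back at 11 by aldol addition and oxidation. Ester 3 is reduced (i-Bu2AlH, CH2Cl2, −78 °C) to {2-fluoro-4-[(3-methylbut-2-en-1-yl)oxy]phenyl}methanol F3, which is oxidised (MnO2, CH2Cl2, rt) to 2-fluoro-4-[(3-methylbut-2-en-1-yl)oxy]benzaldehyde F4. Aldol addition of lithium enolate 10 to F4 (THF, −78 °C) should give 1-(3,4-dimethoxyphenyl)-3-{2-fluoro-4-[(3-methylbut-2-en-1-yl)oxy]phenyl}-3-hydroxy-2-(methoxymethoxy)propan-1-one F5 as a racemic diastereomer mixture, whose configuration is irrelevant. Oxidation of the secondary alcohol (Dess–Martin periodinane, NaHCO3, CH2Cl2) should give 11.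

3. Step 8. Acid may ionise the prenyl ether to a prenyl cation, causing loss of the group or its transfer to ring carbon, in competition with acetal cleavage. The fallback sets out from 8 and comes back at 14, replacing the acid-labile acetal with one removed by fluoride. Alcohol 8 is protected (SEMCl, i-Pr2NEt, CH2Cl2) as 1-(3,4-dimethoxyphenyl)-2-{[2-(trimethylsilyl)ethoxy]methoxy}ethanone F6. Acylation of its lithium enolate with 5, as in step 6, should give rac-1-{2-fluoro-4-[(3-methylbut-2-en-1-yl)oxy]phenyl}-3-(3,4-dimethoxyphenyl)-2-{[2-(trimethylsilyl)ethoxy]methoxy}propane-1,3-dione F7. Cyclisation as in step 7 (K2CO3, DMF) should give 2-(3,4-dimethoxyphenyl)-7-[(3-methylbut-2-en-1-yl)oxy]-3-{[2-(trimethylsilyl)ethoxy]methoxy}-4H-chromen-4-one F8. Fluoride-induced fragmentation (Bu4NF, THF, 50 °C), which leaves the prenyl ether untouched, should then give 14.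

**Further compounds**

F1 | step 7 | 1-{2-hydroxy-4-[(3-methylbut-2-en-1-yl)oxy]phenyl}ethanone | CC(=O)c1ccc(OCC=C(C)C)cc1O
F2 | step 7 | (E)-3-(3,4-dimethoxyphenyl)-1-{2-hydroxy-4-[(3-methylbut-2-en-1-yl)oxy]phenyl}prop-2-en-1-one | COc1ccc(/C=C/C(=O)c2ccc(OCC=C(C)C)cc2O)cc1OC
F3 | step 6 | {2-fluoro-4-[(3-methylbut-2-en-1-yl)oxy]phenyl}methanol | OCc1ccc(OCC=C(C)C)cc1F
F4 | step 6 | 2-fluoro-4-[(3-methylbut-2-en-1-yl)oxy]benzaldehyde | O=Cc1ccc(OCC=C(C)C)cc1F
F5 | step 6 | 1-(3,4-dimethoxyphenyl)-3-{2-fluoro-4-[(3-methylbut-2-en-1-yl)oxy]phenyl}-3-hydroxy-2-(methoxymethoxy)propan-1-one (racemic diastereomer mixture) | COCOC(C(O)c1ccc(OCC=C(C)C)cc1F)C(=O)c1ccc(OC)c(OC)c1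
F6 | step 8 | 1-(3,4-dimethoxyphenyl)-2-{[2-(trimethylsilyl)ethoxy]methoxy}ethanone | C[Si](C)(C)CCOCOCC(=O)c1ccc(OC)c(OC)c1
F7 | step 8 | rac-1-{2-fluoro-4-[(3-methylbut-2-en-1-yl)oxy]phenyl}-3-(3,4-dimethoxyphenyl)-2-{[2-(trimethylsilyl)ethoxy]methoxy}propane-1,3-dione | C[Si](C)(C)CCOCOC(C(=O)c1ccc(OCC=C(C)C)cc1F)C(=O)c1ccc(OC)c(OC)c1
F8 | step 8 | 2-(3,4-dimethoxyphenyl)-7-[(3-methylbut-2-en-1-yl)oxy]-3-{[2-(trimethylsilyl)ethoxy]methoxy}-4H-chromen-4-one | C[Si](C)(C)CCOCOc1c(-c2ccc(OC)c(OC)c2)oc2cc(OCC=C(C)C)ccc2c1=O
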